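**Plan**
- Retrosynthesis first cuts the disubstituted C=C bond next to the ring (Wittig) into a C10 cyclopentane lactol and a C30 polyenyl phosphonium salt; the C30 unit is cut at the disubstituted double bond beside its geranyl end into crocetindialdehyde and a geranyl ylide.
- With the ring numbered as a cyclopentan-1-ol (C1 = C(CH3)OH, C2 = CH bearing the chain, C3 = CH bearing C(CH3)2OH, C4 and C5 = CH2), the ring is cut at C2–C3 and C4–C5 into a three-carbon unit C5–C1–C2 and a two-carbon unit C3–C4.
- Enabling feature: the carbinol carbon on C3 and the first chain carbon on C2 are cis and 1,4-related, so one ester oxygen can bridge them as a cis-fused γ-lactone (3-oxabicyclo[3.3.0]octan-2-one). This temporary lactone ties an acrylate (C3=C4) to a methylenecyclopropane whose CH–C(=CH2)–CH2 unit is C2–C1–C5.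
- Forward: (R)-epichlorohydrin → methylenecyclopropyl carbinol → acrylate → palladium-catalysed [3+2] closing cyclopentane and lactone together → hydration of the exocyclic methylene → MeMgBr cleaves the tether into C(CH3)2OH and CH2OH → oxidation to the lactol → Wittig with the C30 ylide.
- Stereochemistry: C2 comes from epichlorohydrin (cyclopropane stereocentre carried over with retention), C3 from the enforced cis ring fusion, C1 from oxygen delivery to the convex face of the bicyclic lactone; the E double bonds come from Wittig reactions followed by Z→E equilibration.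

Key step: step 3

Assumption: in step 1 the ylide is taken to attack the oxirane CH2 of epichlorohydrin (chloride leaving only in the epoxide transposition), so that (R)-epichlorohydrin gives the (R)-carbinol; if direct displacement of chloride were the main path, (S)-epichlorohydrin would be used without other change.

Step 1
Reactants: 1 (2R)-2-(chloromethyl)oxirane [(R)-epichlorohydrin]
Product: 4 [(1R)-2-methylidenecyclopropyl]methanol, via epoxyethylphosphonium chloride 2 (not isolated), via cyclopropylphosphonium betaine 3 (not isolated)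
Conditions: MePPh3Br, n-BuLi, THF, 0 °C; 1, 0 °C to rt; n-BuLi (2 equiv.), −20 °C to rt; (CH2O)n, rt
Reagents that add atoms: methyltriphenylphosphonium bromide, C[P+](c1ccccc1)(c1ccccc1)c1ccccc1.[Br-] (gives the ring carbon that carries the methylidene group); paraformaldehyde as formaldehyde, C=O (gives the exocyclic CH2)
Why: Tandem ylide alkylation, cyclopropanation and Wittig methylenation: the ylide opens the oxirane at CH2, the alkoxide closes onto CH2Cl to give 2, the ylide derived from 2 opens this transposed epoxide by 3-exo-tet attack with inversion to give 3, and the cyclopropyl ylide formed with further base is methylenated by formaldehyde, so the single stereocentre of 4 derives from 1.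

Step 2
Reactants: 4 [(1R)-2-methylidenecyclopropyl]methanol; 5 prop-2-enoyl chloride
Product: 6 [(1R)-2-methylidenecyclopropyl]methyl prop-2-enoate
Conditions: Et3N, DMAP (cat.), BHT (trace), CH2Cl2, 0 °C
Reagents that add atoms: none
Why: Acylation of a primary alcohol by an acid chloride installs the acrylate that serves both as two-carbon partner and as temporary ester tether; the stereocentre is not touched.

Step 3
Reactants: 6 [(1R)-2-methylidenecyclopropyl]methyl prop-2-enoate
Product: 7 (3aR,6aR)-4-methylidenehexahydro-1H-cyclopenta[c]furan-1-one (cis-fused)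
Conditions: Pd2(dba)3·CHCl3 (5 mol%), P(OiPr)3 (30 mol%), toluene (0.01 M, slow addition of 6), 110 °C
Reagents that add atoms: none
Why: Zerovalent palladium inserts into the distal C–C bond of the methylenecyclopropane (ring CH–ring CH2) to give a 2-methylidenepalladacyclobutane of divalent palladium, the tethered acrylate C=C inserts into the Pd–CH2 bond with carbon going to the β-carbon, and C–C reductive elimination joins the α-carbon to the former cyclopropane CH, so that the bonds C5–C6 and C3a–C6a of 7 form in one operation. The closest known reaction type is the palladium-catalysed intramolecular [3+2] cycloaddition of methylenecyclopropanes with tethered alkynes and electron-poor alkenes, which is stereospecific at the cyclopropane carbon. Two rings close: the cyclopentane by [3+2] union of the CH–C(=CH2)–CH2 unit with the acrylate CH=CH2, and the γ-lactone as a 5-exo closure when the α-carbon bonds to the tether-bearing CH. The stereocentre C3a is the cyclopropane stereocentre of 6 carried over with retention (oxidative addition and reductive elimination both proceed with retention at carbon), and the new stereocentre C6a is fixed by the three-atom ester tether, which allows only the cis-fused bicyclo[3.3.0] lactone. The step needs distal ring opening (secured by the phosphite-ligated catalyst and by a tether that can reach only the ring CH), intramolecular reaction (secured by high dilution, the acrylate being the only electron-poor alkene) and ring closure faster than equilibration through an open trimethylenemethane complex, which would erode the enantiomeric purity.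

Step 4
Reactants: 7 (3aR,6aR)-4-methylidenehexahydro-1H-cyclopenta[c]furan-1-one
Product: 8 (3aS,4R,6aR)-4-hydroxy-4-methylhexahydro-1H-cyclopenta[c]furan-1-one (OH cis to the ring-fusion hydrogens)
Conditions: Co(acac)2 (20 mol%), PhSiH3, O2 (1 atm), THF, rt
Reagents that add atoms: dioxygen, O=O (gives the hydroxyl oxygen)
Why: Mukaiyama hydration (hydrogen-atom transfer from a cobalt hydride to the 1,1-disubstituted alkene, then capture of the tertiary radical by O2) gives the Markovnikov tertiary alcohol, and oxygen should enter on the convex face of the cis-fused bicycle, anti to the lactone CH2 on the neighbouring ring-fusion carbon, which places OH trans to that arm as the target requires.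

Step 5
Reactants: 8 (3aS,4R,6aR)-4-hydroxy-4-methylhexahydro-1H-cyclopenta[c]furan-1-one
Product: 9 (1R,2S,3R)-2-(hydroxymethyl)-3-(2-hydroxypropan-2-yl)-1-methylcyclopentan-1-ol
Conditions: MeMgBr (5 equiv.), THF, 0 °C to rt; then aq. NH4Cl
Reagents that add atoms: methylmagnesium bromide, C[Mg]Br (two methyl groups)
Why: Double Grignard addition to the lactone carbonyl turns it into the 2-hydroxypropan-2-yl group and cleaves the ester tether to release the primary alcohol; no stereocentre is changed because the intermediate methyl ketone should add faster than it enolises.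

Step 6
Reactants: 9 (1R,2S,3R)-2-(hydroxymethyl)-3-(2-hydroxypropan-2-yl)-1-methylcyclopentan-1-ol
Product: 11 (3aR,6R,6aR)-3,3,6-trimethylhexahydro-1H-cyclopenta[c]furan-1,6-diol (lactol as anomeric mixture), via hydroxy aldehyde 10 (not isolated)
Conditions: Dess–Martin periodinane (1.1 equiv.), pyridine, CH2Cl2, 0 °C
Reagents that add atoms: none
Why: Dess–Martin oxidation touches only the primary alcohol, and aldehyde 10 should be trapped at once by the cis tertiary hydroxyl as the five-membered lactol, which is the form that is isolated and which shields the β-hydroxy aldehyde from epimerisation and loss of water.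

Step 7
Reactants: 12 (2E)-1-bromo-3,7-dimethylocta-2,6-diene (geranyl bromide); 13 triphenylphosphine
Product: 14 [(2E)-3,7-dimethylocta-2,6-dien-1-yl]triphenylphosphonium bromide
Conditions: toluene, rt
Reagents that add atoms: none
Why: SN2 quaternisation of the primary allylic bromide by the phosphine, with the E double bond unchanged.

Step 8
Reactants: 14 [(2E)-3,7-dimethylocta-2,6-dien-1-yl]triphenylphosphonium bromide; 15 (2E,4E,6E,8E,10E,12E,14E)-2,6,11,15-tetramethylhexadeca-2,4,6,8,10,12,14-heptaenedial (crocetindialdehyde)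
Product: 18 (2E,4E,6E,8E,10E,12E,14E,16E,18E)-2,6,11,15,19,23-hexamethyltetracosa-2,4,6,8,10,12,14,16,18,22-decaenal, via geranylidene ylide 16 (not isolated), via 16Z aldehyde 17 (not isolated)
Conditions: NaN(SiMe3)2, THF, −78 °C; add to 15 (3 equiv.), −78 °C to rt; then I2 (cat.), CH2Cl2, daylight, rt
Reagents that add atoms: none
Why: Wittig olefination of one formyl group of the dialdehyde (used in excess) by allylic ylide 16 forms the new disubstituted double bond as an E/Z mixture (17 beside 18), which iodine-catalysed equilibration should convert into the all-E aldehyde.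

Step 9
Reactants: 18 (all-E)-2,6,11,15,19,23-hexamethyltetracosa-2,4,6,8,10,12,14,16,18,22-decaenal
Product: 19 (2E,4E,6E,8E,10E,12E,14E,16E,18E)-2,6,11,15,19,23-hexamethyltetracosa-2,4,6,8,10,12,14,16,18,22-decaen-1-ol
Conditions: NaBH4, EtOH/THF, 0 °C
Reagents that add atoms: none
Why: 1,2-Reduction of the conjugated aldehyde by borohydride leaves the polyene untouched.

Step 10
Reactants: 19 (all-E)-2,6,11,15,19,23-hexamethyltetracosa-2,4,6,8,10,12,14,16,18,22-decaen-1-ol
Product: 20 [(2E,4E,6E,8E,10E,12E,14E,16E,18E)-2,6,11,15,19,23-hexamethyltetracosa-2,4,6,8,10,12,14,16,18,22-decaen-1-yl]triphenylphosphonium bromide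
Conditions: Ph3P·HBr, MeOH/CH2Cl2, rt, dark
Reagents that add atoms: triphenylphosphine hydrobromide, Br.P(c1ccccc1)(c1ccccc1)c1ccccc1 (phosphonium group and bromide)
Why: The acid ionises the polyenyl allylic alcohol and the phosphine should trap the delocalised cation at its primary terminus, which keeps the polyene fully conjugated (the usual preparation of carotenoid Wittig salts).

Step 11
Reactants: 20 C30 phosphonium bromide; 11 (3aR,6R,6aR)-3,3,6-trimethylhexahydro-1H-cyclopenta[c]furan-1,6-diol
Product: 23 (1R,2R,3R)-2-[(1E,3E,5E,7E,9E,11E,13E,15E,17E,19E)-3,7,12,16,20,24-hexamethylpentacosa-1,3,5,7,9,11,13,15,17,19,23-undecaen-1-yl]-3-(2-hydroxypropan-2-yl)-1-methylcyclopentan-1-ol, via C30 ylide 21 (not isolated), via 1Z isomer 22 (not isolated)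
Conditions: 1,2-epoxybutane, 65 °C, dark, argon; then heptane, reflux
Reagents that add atoms: none
Why: Wittig olefination under near-neutral conditions: bromide opens the epoxide to an alkoxide that generates ylide 21, which intercepts the small equilibrium share of the ring-opened formyl tautomer of lactol 11 (the hydroxy aldehyde 10 that first arises in step 6), so the stereocentre next to the formyl group and the β-hydroxyl should survive, and the Z isomer 22 at the new disubstituted double bond is equilibrated thermally to the all-E target.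

**Compound list**
1 | (2R)-2-(chloromethyl)oxirane, (R)-epichlorohydrin | ClC[C@H]1CO1 | starting material
2 | {2-[(2R)-oxiran-2-yl]ethyl}triphenylphosphonium chloride | [Cl-].C1O[C@@H]1CC[P+](c1ccccc1)(c1ccccc1)c1ccccc1 | intermediate
3 | [(2S)-2-(oxidomethyl)cyclopropyl]triphenylphosphonium (betaine) | [O-]C[C@@H]1CC1[P+](c1ccccc1)(c1ccccc1)c1ccccc1 | intermediate
4 | [(1R)-2-methylidenecyclopropyl]methanol | OC[C@@H]1CC1=C | intermediate
5 | prop-2-enoyl chloride | C=CC(Cl)=O | starting material
6 | [(1R)-2-methylidenecyclopropyl]methyl prop-2-enoate | C=CC(=O)OC[C@@H]1CC1=C | intermediate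
7 | (3aR,6aR)-4-methylidenehexahydro-1H-cyclopenta[c]furan-1-one | O=C1OC[C@@H]2[C@H]1CCC2=C | intermediate
8 | (3aS,4R,6aR)-4-hydroxy-4-methylhexahydro-1H-cyclopenta[c]furan-1-one | O=C1OC[C@@H]2[C@H]1CC[C@@]2(C)O | intermediate
9 | (1R,2S,3R)-2-(hydroxymethyl)-3-(2-hydroxypropan-2-yl)-1-methylcyclopentan-1-ol | OC[C@@H]1[C@H](C(C)(C)O)CC[C@@]1(C)O | intermediate
10 | (1R,2R,5R)-2-hydroxy-5-(2-hydroxypropan-2-yl)-2-methylcyclopentane-1-carbaldehyde | O=C[C@@H]1[C@H](C(C)(C)O)CC[C@@]1(C)O | intermediate
11 | (3aR,6R,6aR)-3,3,6-trimethylhexahydro-1H-cyclopenta[c]furan-1,6-diol | CC1(C)OC(O)[C@@H]2[C@H]1CC[C@@]2(C)O | intermediate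
12 | (2E)-1-bromo-3,7-dimethylocta-2,6-diene | CC(C)=CCC/C(C)=C/CBr | starting material
13 | triphenylphosphine | c1ccc(cc1)P(c1ccccc1)c1ccccc1 | starting material
14 | [(2E)-3,7-dimethylocta-2,6-dien-1-yl]triphenylphosphonium bromide | CC(C)=CCC/C(C)=C/C[P+](c1ccccc1)(c1ccccc1)c1ccccc1.[Br-] | intermediate
15 | (2E,4E,6E,8E,10E,12E,14E)-2,6,11,15-tetramethylhexadeca-2,4,6,8,10,12,14-heptaenedial | O=C/C(C)=C/C=C/C(C)=C/C=C/C=C(C)/C=C/C=C(C)/C=O | starting material
16 | [(2E)-3,7-dimethylocta-2,6-dien-1-ylidene]triphenylphosphorane | CC(C)=CCC/C(C)=C/C=P(c1ccccc1)(c1ccccc1)c1ccccc1 | intermediate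
17 | (2E,4E,6E,8E,10E,12E,14E,16Z,18E)-2,6,11,15,19,23-hexamethyltetracosa-2,4,6,8,10,12,14,16,18,22-decaenal | CC(C)=CCC/C(C)=C/C=C\C(C)=C\C=C\C(C)=C\C=C\C=C(C)\C=C\C=C(C)\C=O | intermediate
18 | (2E,4E,6E,8E,10E,12E,14E,16E,18E)-2,6,11,15,19,23-hexamethyltetracosa-2,4,6,8,10,12,14,16,18,22-decaenal | CC(C)=CCC/C(C)=C/C=C/C(C)=C/C=C/C(C)=C/C=C/C=C(C)/C=C/C=C(C)/C=O | intermediate
19 | (2E,4E,6E,8E,10E,12E,14E,16E,18E)-2,6,11,15,19,23-hexamethyltetracosa-2,4,6,8,10,12,14,16,18,22-decaen-1-ol | CC(C)=CCC/C(C)=C/C=C/C(C)=C/C=C/C(C)=C/C=C/C=C(C)/C=C/C=C(C)/CO | intermediate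
20 | [(2E,4E,6E,8E,10E,12E,14E,16E,18E)-2,6,11,15,19,23-hexamethyltetracosa-2,4,6,8,10,12,14,16,18,22-decaen-1-yl]triphenylphosphonium bromide | CC(C)=CCC/C(C)=C/C=C/C(C)=C/C=C/C(C)=C/C=C/C=C(C)/C=C/C=C(C)/C[P+](c1ccccc1)(c1ccccc1)c1ccccc1.[Br-] | intermediate
21 | [(2E,4E,6E,8E,10E,12E,14E,16E,18E)-2,6,11,15,19,23-hexamethyltetracosa-2,4,6,8,10,12,14,16,18,22-decaen-1-ylidene]triphenylphosphorane | CC(C)=CCC/C(C)=C/C=C/C(C)=C/C=C/C(C)=C/C=C/C=C(C)/C=C/C=C(C)/C=P(c1ccccc1)(c1ccccc1)c1ccccc1 | intermediate
22 | (1R,2R,3R)-2-[(1Z,3E,5E,7E,9E,11E,13E,15E,17E,19E)-3,7,12,16,20,24-hexamethylpentacosa-1,3,5,7,9,11,13,15,17,19,23-undecaen-1-yl]-3-(2-hydroxypropan-2-yl)-1-methylcyclopentan-1-ol | CC(C)=CCC/C(C)=C/C=C/C(C)=C/C=C/C(C)=C/C=C/C=C(C)/C=C/C=C(C)/C=C\[C@@H]1[C@H](C(C)(C)O)CC[C@@]1(C)O | intermediate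
23 | (1R,2R,3R)-2-[(1E,3E,5E,7E,9E,11E,13E,15E,17E,19E)-3,7,12,16,20,24-hexamethylpentacosa-1,3,5,7,9,11,13,15,17,19,23-undecaen-1-yl]-3-(2-hydroxypropan-2-yl)-1-methylcyclopentan-1-ol (chain and 2-hydroxypropan-2-yl cis, ring OH trans to the chain) | CC(C)=CCC/C(C)=C/C=C/C(C)=C/C=C/C(C)=C/C=C/C=C(C)/C=C/C=C(C)/C=C/[C@@H]1[C@H](C(C)(C)O)CC[C@@]1(C)O | target

Total step count: 11. Longest linear sequence: 7 steps (steps 1 to 6, then step 11).

**Steps most likely to fail**

Step 3. The acrylate ester prefers the rotamer that holds the C=C bond away from the palladacycle, so insertion may be slow and intermolecular cycloaddition or oligomerisation may take over. Equilibration of the palladacycle through an open trimethylenemethane complex may also erode the enantiomeric purity. The fallback sets out from alcohol 4 and changes the two-carbon partner to an alkyne, the partner for which this stereospecific cycloaddition is best established. Esterification of 4 with propiolic acid (DCC, DMAP cat., CH2Cl2, 0 °C) would give [(1R)-2-methylidenecyclopropyl]methyl prop-2-ynoate F1. The same Pd2(dba)3/P(OiPr)3 catalyst in toluene at 100 °C should then give the dienyl butenolide (3aS)-4-methylidene-3,3a,4,5-tetrahydro-1H-cyclopenta[c]furan-1-one F2. 1,4-Reduction of the butenolide with [(Ph3P)CuH]6 (benzene, rt) and protonation of the enolate to the only unstrained, cis-fused lactone sets the second ring-fusion centre after the fact. The fallback comes back to the route at lactone 7.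

Step 11. The ring-opened form of the lactol is a β-hydroxy aldehyde, so loss of water, retro-aldol opening or epimerisation next to the formyl group may compete, and the reaction may be slow because little of the open form is present. The fallback sets out from triol 9 and aldehyde 18 and reverses the polarity of the coupling (Julia–Kocienski olefination), so that no ring aldehyde is needed. Mitsunobu reaction of the primary alcohol of 9 with 1-phenyl-1H-tetrazole-5-thiol (PPh3, DIAD, THF, 0 °C) would give (1R,2R,3R)-3-(2-hydroxypropan-2-yl)-1-methyl-2-{[(1-phenyl-1H-tetrazol-5-yl)sulfanyl]methyl}cyclopentan-1-ol F3. Oxidation with H2O2 and (NH4)6Mo7O24 (cat.) in EtOH would give the sulfone (1R,2R,3R)-3-(2-hydroxypropan-2-yl)-1-methyl-2-{[(1-phenyl-1H-tetrazol-5-yl)sulfonyl]methyl}cyclopentan-1-ol F4. Silylation of both tertiary hydroxyls (Me3SiOSO2CF3, 2,6-lutidine, CH2Cl2, −78 °C) would give 1-phenyl-5-({(1R,2R,5R)-2-methyl-2-[(trimethylsilyl)oxy]-5-{2-[(trimethylsilyl)oxy]propan-2-yl}cyclopentyl}methanesulfonyl)-1H-tetrazole F5. Deprotonation with KN(SiMe3)2 (THF, −78 °C) in the presence of 18 would give the bis(trimethylsilyl) ether of 23 F6 after thermal Z→E equilibration. Bu4NF (THF, 0 °C) then frees both hydroxyls, and the fallback comes back at target 23.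

Step 1. Attack of the ylide at the CH2Cl carbon in competition with oxirane opening would lead to the enantiomer and lower the enantiomeric purity, and methylenation of the hindered cyclopropyl ylide may be inefficient. The fallback sets out from epichlorohydrin 1 and replaces the phosphorus ylide by a sulfonyl carbanion, for which oxirane opening is the established path, with the methylidene group made by a separate elimination. Methyl phenyl sulfone with n-BuLi (2.2 equiv., THF, −78 °C to rt) would give [(1S)-2-(benzenesulfonyl)cyclopropyl]methanol F7 by epoxide opening, epoxide transposition and 3-exo-tet closure. TBSCl and imidazole (DMF) would give tert-butyl{[(1S)-2-(benzenesulfonyl)cyclopropyl]methoxy}dimethylsilane F8. Lithiation next to the sulfone (n-BuLi, THF, −78 °C) and alkylation with (iodomethyl)trimethylsilane would give tert-butyl({(1S)-2-(benzenesulfonyl)-2-[(trimethylsilyl)methyl]cyclopropyl}methoxy)dimethylsilane F9. Bu4NF (THF, reflux) should then bring about the 1,2-elimination of sulfinate and silyl group and remove the silyl ether, and the fallback comes back at alcohol 4.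

**Further compounds**
F1 | step 3 | [(1R)-2-methylidenecyclopropyl]methyl prop-2-ynoate | C#CC(=O)OC[C@@H]1CC1=C
F2 | step 3 | (3aS)-4-methylidene-3,3a,4,5-tetrahydro-1H-cyclopenta[c]furan-1-one | C=C1CC=C2C(=O)OC[C@@H]12
F3 | step 11 | (1R,2R,3R)-3-(2-hydroxypropan-2-yl)-1-methyl-2-{[(1-phenyl-1H-tetrazol-5-yl)sulfanyl]methyl}cyclopentan-1-ol | c1ccccc1-n1nnnc1SC[C@@H]2[C@H](C(C)(C)O)CC[C@@]2(C)O
F4 | step 11 | (1R,2R,3R)-3-(2-hydroxypropan-2-yl)-1-methyl-2-{[(1-phenyl-1H-tetrazol-5-yl)sulfonyl]methyl}cyclopentan-1-ol | c1ccccc1-n1nnnc1S(=O)(=O)C[C@@H]2[C@H](C(C)(C)O)CC[C@@]2(C)O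
F5 | step 11 | 1-phenyl-5-({(1R,2R,5R)-2-methyl-2-[(trimethylsilyl)oxy]-5-{2-[(trimethylsilyl)oxy]propan-2-yl}cyclopentyl}methanesulfonyl)-1H-tetrazole | c1ccccc1-n1nnnc1S(=O)(=O)C[C@@H]2[C@H](C(C)(C)O[Si](C)(C)C)CC[C@@]2(C)O[Si](C)(C)C
F6 | step 11 | bis(trimethylsilyl) ether of 23 (both tertiary hydroxyls silylated) | CC(C)=CCC/C(C)=C/C=C/C(C)=C/C=C/C(C)=C/C=C/C=C(C)/C=C/C=C(C)/C=C/[C@@H]1[C@H](C(C)(C)O[Si](C)(C)C)CC[C@@]1(C)O[Si](C)(C)C
F7 | step 1 | [(1S)-2-(benzenesulfonyl)cyclopropyl]methanol | OC[C@@H]1CC1S(=O)(=O)c1ccccc1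
F8 | step 1 | tert-butyl{[(1S)-2-(benzenesulfonyl)cyclopropyl]methoxy}dimethylsilane | CC(C)(C)[Si](C)(C)OC[C@@H]1CC1S(=O)(=O)c1ccccc1
F9 | step 1 | tert-butyl({(1S)-2-(benzenesulfonyl)-2-[(trimethylsilyl)methyl]cyclopropyl}methoxy)dimethylsilane | CC(C)(C)[Si](C)(C)OC[C@@H]1CC1(C[Si](C)(C)C)S(=O)(=O)c1ccccc1
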